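The easy step comes first: if a curve bends like a single exponential, its first two readings give a starting rate by hand.

| flask | starting material | reagent | free catalyst | time |
|---|---|---|---|---|
| epsilon | 100 mM | 150 mM | 0.500 mM |  |
| zeta | 40.0 mM | 90.0 mM | 0.500 mM |  |
| alpha | 100 mM | 150 mM | 1.50 mM |  |
| theta | 100 mM | 300 mM | 0.500 mM |  |
| gamma | 300 mM | 300 mM | 0.500 mM | 22 h |

| epsilon run: time / h | epsilon run: [target] / mM | zeta run: time / h | zeta run: [target] / mM | alpha run: time / h | alpha run: [target] / mM | theta run: time / h | theta run: [target] / mM |
|---|---|---|---|---|---|---|---|
| 4.4 | 17.5 | 4.4 | 4.7 | 4.4 | 30.5 | 4.4 | 31.7 |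
| 8.8 | 28.3 | 8.8 | 7.7 | 8.8 | 43.7 | 8.8 | 46.8 |
| 13 | 34.2 | 13 | 9.8 | 13 | 50.5 | 13 | 53.8 |
| 18 | 39.3 | 18 | 10.7 | 18 | 53.1 | 18 | 56.8 |
| 22 | 39.1 | 22 | 12.5 | 22 | 52.8 | 22 | 57.6 |

(scatter of a reading: 0.5 mM)

* the exponent of [free catalyst] in the starting rate at the charge of the epsilon run (at the point where two percent of the starting material have become target)
* the exponent of [starting material] in the starting rate at the charge of the epsilon run (at the point where two percent of the starting material have become target) (one fixed amount of target, the same in the runs compared)
* target in the gamma run at 22 h, as a share of the starting material charged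

- Overall: starting material + reagent -> target, with free catalyst as catalyst.
- Constant volume, constant temperature.
- An order is taken over about fifteen percent of the charge, up and down.

I fit each flask through its readings at 4.4 h and 8.8 h, which gives starting rates of 5.01 mM h⁻¹ for the epsilon flask, 1.33 mM h⁻¹ for the zeta flask, 10.2 mM h⁻¹ for the alpha flask and 10.2 mM h⁻¹ for the theta flask. The theta flask has 300 mM of reagent against 150 mM in the epsilon flask, and its rate ratio of 2.04 makes an order of 1.03. With the reagent's part divided out, the zeta flask's starting rate is 0.441 of the epsilon flask's on a charge ratio of 0.400, so I take starting material as first order. The alpha flask has 1.50 mM of catalyst against 0.500 mM in the epsilon flask, and its rate ratio of 2.04 makes an average order of 0.649 across that span. The order asked for is local, though. If free catalyst pairs quickly into catalyst dimer and the rate follows what stays free, that ratio leaves 0.274 mM free in the epsilon flask, about half of the charge, and a local order of 0.689.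

Dividing the epsilon flask's starting rate by its two charges gives a second-order constant of 0.334 M⁻¹ h⁻¹, and the gamma flask shares that flask's catalyst charge. Integrated with no loss, this constant gives 0.206 M of target in the gamma flask at 22 h. The same integration gives 0.0571 M for the epsilon flask, whose reading is 39.1 mM. That reading over the loss-free figure is the kept share 0.684, and applied to the gamma flask it gives 47.1% of the charge.

The weak link is that this share comes from one flask. The theta flask has the gamma reagent charge, and its loss-free 0.0834 M against its reading of 57.6 mM gives a share of 0.691, so I commit.

The forecast, reached by its own reckoning, says 0.65 for free catalyst, 1 for starting material and 47%, and it reads the catalyst order as pointing to “an off-cycle reservoir such as a dimer”.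

The gamma flask gives 48.4% of its starting material as target, with orders of 0.68 in free catalyst and 1.0 in starting material.

    2 free catalyst ⇌ catalyst dimer, settled at all times (1830 M⁻¹)
    free catalyst + starting material + reagent → target + free catalyst (1307 M⁻² h⁻¹)
    target → decomposed product (0.01591 h⁻¹)
    starting material → decomposed substrate (0.02128 h⁻¹)

Main steps alone leave a residual of 11 scatter units. The gamma kept share comes to 0.703. For the zeta flask, the loss-free integration gives 0.0178 M, the kept share brings that to 0.0122 M, and the zeta reading at that time is 12.5 mM.

The earlier runs and the new flask were computed with made-up constants, and the scatter is random.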